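**Plan**

1. Labdane numbering is used (ring A = C1–C5, C10; ring B = C5–C10). The retrosynthesis cuts, in this order: the silyl group at O15 and the acetyl group at O7; C8–C17 (methyl addition to an 8-ketone); C9–C11 (side-chain organometallic onto a C9 carbonyl); C8–C9 and C5–C6 of ring B; and C10–C5 and C10–C1 of ring A.
2. Ring A arises first, by a one-carbon ring enlargement. C10 is a quaternary carbon (CH3, C9) between the CH2 carbon C1 and C5, and C5 has the gem-dimethyl carbon C4 on its other side. Ring A without C10 is therefore 2,2-dimethylcyclopentanone (carbonyl = C5), and C10 with C20 and C9 is a 2-diazopropanoate; insertion with migration of C1 gives the six-membered β-keto ester.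
3. Ring B is then built on the C5 ketone and the C9 ester with methyl propargyl ether as C6–C8 (alkynylation, Meyer–Schuster rearrangement, Claisen closure). The side chain, made separately, is joined at C9 by a Stork–Danheiser sequence.
4. Stereochemistry: C10 from the chiral Lewis acid of the ring enlargement; C5 by hydrogenation anti to the axial methyl groups; C7 by Luche reduction; C9 by α-protonation next to the C8 ketone; C8 by equatorial attack of the methyl nucleophile; 13E by syn-carbometalation.

Key step: step 2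

Remark: diones 9 and 10 are drawn as their C7-enol/C9-keto tautomers; 7 and 19 are epimer mixtures at a carbinol carbon that is destroyed later; 8 is an E/Z mixture (Z drawn); the catalyst antipode in step 2 is the one found to give (S)-4.

**Route**

Step 1
Reactants: 1 ethyl 2-methyl-3-oxobutanoate
Product: 2 ethyl 2-diazopropanoate
Conditions: p-ABSA, DBU, MeCN, 0 °C → rt
Reagents that add atoms: 4-acetamidobenzenesulfonyl azide (p-ABSA), CC(=O)Nc1ccc(cc1)S(=O)(=O)N=[N+]=[N-]
Why: Regitz deacylative diazo transfer, in which the triazoline adduct of the β-keto ester enolate should collapse with transfer of the acetyl group to the sulfonamide and leave the mono-acceptor diazo ester.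

Step 2
Reactants: 3 2,2-dimethylcyclopentan-1-one; 2 ethyl 2-diazopropanoate
Product: 4 ethyl (1S)-1,3,3-trimethyl-2-oxocyclohexane-1-carboxylate
Conditions: Sc(OTf)3 (10 mol%), chiral N,N′-dioxide ligand (11 mol%), CH2Cl2, −20 → 0 °C, slow addition of 2
Reagents that add atoms: none
Why: Proposed new method: the Lewis-acid-bound C5 carbonyl of 3 should be attacked by the nucleophilic diazo carbon of 2 (the future C10) to give a β-diazonio alkoxide, and C1, the only unsubstituted α-carbon, should then shift from C5 to C10 anti to the leaving N2, so that C10 is inserted between C5 and C1 (Tiffeneau–Demjanov-type diazo ester homologation). The closest known reaction type is the chiral Lewis acid catalysed ring expansion of cycloalkanones with α-alkyl-α-diazo esters to α-quaternary cyclic β-keto esters; new here are the ketone with a fully substituted α-carbon and the five- to six-membered case. No ring is closed: ring A arises from the cyclopentanone by a one-carbon enlargement through a 1,2-shift, the C5–C10 bond being made by carbonyl addition. The only new stereocentre, C10, is set by the chiral Lewis acid, which fixes the face of the diazo carbon that bonds to C5 and the rotamer from which C1 migrates. The step needs migration of C1 and not of C4, and ring enlargement and not epoxide formation; the gem-dimethyl group on C4 disfavours the shift of C4 to the crowded C10, and strong carbonyl activation with slow addition of 2 favours the 1,2-shift.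

Step 3
Reactants: 4 ethyl (1S)-1,3,3-trimethyl-2-oxocyclohexane-1-carboxylate; 5 3-methoxyprop-1-yne
Product: 7 ethyl (1S)-2-hydroxy-2-(3-methoxyprop-1-yn-1-yl)-1,3,3-trimethylcyclohexane-1-carboxylate (C2 epimers), via lithium acetylide 6 (not isolated)
Conditions: 5, n-BuLi, THF, −78 °C; CeCl3; then 4, −78 → −40 °C; AcOH quench at −78 °C
Reagents that add atoms: none
Why: 1,2-addition of a slim alkynyl-cerium nucleophile to the non-enolisable C5 ketone should be faster than attack on the neopentyl ester, the cold acidic quench should keep the alkoxide from retro-aldol cleavage, and the configuration of the new carbinol centre is of no consequence.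

Step 4
Reactants: 7 ethyl (1S)-2-hydroxy-2-(3-methoxyprop-1-yn-1-yl)-1,3,3-trimethylcyclohexane-1-carboxylate
Product: 8 ethyl (1S)-2-(3-methoxy-2-oxopropylidene)-1,3,3-trimethylcyclohexane-1-carboxylate (E/Z mixture)
Conditions: (Ph3SiO)3V=O (5 mol%), Ph3SiOH (10 mol%), xylene, 140 °C
Reagents that add atoms: none
Why: Meyer–Schuster rearrangement through a [3,3] shift of the propargyl vanadate to the allenyl vanadate, with the Rupe path closed because C4 and C10 carry no hydrogen.

Step 5
Reactants: 8 ethyl (1S)-2-(3-methoxy-2-oxopropylidene)-1,3,3-trimethylcyclohexane-1-carboxylate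
Product: 9 (8aS)-3-hydroxy-2-methoxy-5,5,8a-trimethyl-6,7,8,8a-tetrahydronaphthalen-1(5H)-one
Conditions: KOtBu (2.2 equiv), THF, 0 °C → rt; 1 M HCl; recovered (E)-8 re-equilibrated (cat. I2, hν) and recycled
Reagents that add atoms: none
Why: intramolecular Claisen (Dieckmann-type) acylation of the C8 ketone enolate by the C9 ester should close ring B (6-exo-trig) from the (Z)-enone and be driven by deprotonation of the 2-methoxy-1,3-dione.

Step 6
Reactants: 9 (8aS)-3-hydroxy-2-methoxy-5,5,8a-trimethyl-6,7,8,8a-tetrahydronaphthalen-1(5H)-one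
Product: 10 (4aS,8aS)-3-hydroxy-2-methoxy-5,5,8a-trimethyl-4a,5,6,7,8,8a-hexahydronaphthalen-1(4H)-one
Conditions: H2 (3 atm), 10% Pd/C, EtOAc, rt
Reagents that add atoms: none
Why: catalytic hydrogenation of the conjugated C5=C6 bond should take place from the α-face, because the β-face of C5 is covered by the axial methyl groups on C10 and C4, which sets the trans ring fusion (5α-H).

Step 7
Reactants: 10 (4aS,8aS)-3-hydroxy-2-methoxy-5,5,8a-trimethyl-4a,5,6,7,8,8a-hexahydronaphthalen-1(4H)-one
Product: 11 (4aS,8aS)-2,3-dimethoxy-5,5,8a-trimethyl-4a,5,6,7,8,8a-hexahydronaphthalen-1(4H)-one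
Conditions: HC(OMe)3, MeOH, TsOH (cat.), rt
Reagents that add atoms: trimethyl orthoformate, COC(OC)OC; methanol, CO
Why: acid-catalysed enol ether formation under equilibrating conditions should put the methoxy group on the less hindered C7 oxygen and leave the carbonyl at C9 next to the quaternary C10, as is known for 4,4-dimethylcyclohexane-1,3-dione.

Step 8
Reactants: 12 tert-butyl(but-3-yn-1-yloxy)dimethylsilane
Product: 14 (E)-5-(tert-butyldimethylsilyloxy)-3-methylpent-2-en-1-ol, via alkenylalane 13 (not isolated)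
Conditions: Me3Al, Cp2ZrCl2 (cat.), CH2Cl2, 0 °C → rt; then n-BuLi, (CH2O)n, THF, −78 °C → rt
Reagents that add atoms: trimethylaluminium, C[Al](C)C; formaldehyde (as paraformaldehyde), C=O
Why: Negishi zirconium-catalysed carboalumination adds CH3 and Al syn across the alkyne, and hydroxymethylation of the alanate with retention should fix the (E)-trisubstituted alkene of the side chain.

Step 9
Reactants: 14 (E)-5-(tert-butyldimethylsilyloxy)-3-methylpent-2-en-1-ol
Product: 15 (E)-5-(tert-butyldimethylsilyloxy)-1-(tert-butyldiphenylsilyloxy)-3-methylpent-2-ene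
Conditions: TBDPSCl, imidazole, DMF, rt
Reagents that add atoms: tert-butyl(chloro)diphenylsilane, CC(C)(C)[Si](Cl)(c1ccccc1)c1ccccc1
Why: standard silylation of the primary allylic alcohol with a group that survives the later acidic steps.

Step 10
Reactants: 15 (E)-5-(tert-butyldimethylsilyloxy)-1-(tert-butyldiphenylsilyloxy)-3-methylpent-2-ene
Product: 16 (E)-5-(tert-butyldiphenylsilyloxy)-3-methylpent-3-en-1-ol
Conditions: PPTS (cat.), MeOH, rt
Reagents that add atoms: none
Why: mild acid methanolysis should cleave the primary TBS ether selectively and leave the more robust TBDPS ether.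

Step 11
Reactants: 16 (E)-5-(tert-butyldiphenylsilyloxy)-3-methylpent-3-en-1-ol
Product: 17 (E)-tert-butyl[(5-iodo-3-methylpent-2-en-1-yl)oxy]diphenylsilane
Conditions: I2, PPh3, imidazole, CH2Cl2, 0 °C
Reagents that add atoms: iodine, II
Why: Appel-type iodination of the primary homoallylic alcohol by SN2 displacement of the oxyphosphonium group.

Step 12
Reactants: 17 (E)-tert-butyl[(5-iodo-3-methylpent-2-en-1-yl)oxy]diphenylsilane; 11 (4aS,8aS)-2,3-dimethoxy-5,5,8a-trimethyl-4a,5,6,7,8,8a-hexahydronaphthalen-1(4H)-one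
Product: 20 (5S,10S)-15-(tert-butyldiphenylsilyloxy)-8-methoxy-17-norlabda-8,13E-dien-7-one, via alkyllithium 18 (not isolated), via tertiary carbinol 19 (not isolated)
Conditions: 17, t-BuLi (2 equiv), Et2O, −78 °C; CeCl3, THF; 11, −78 → 0 °C; then 1 M HCl, THF, 0 °C
Reagents that add atoms: water, O
Why: Stork–Danheiser sequence, in which 1,2-addition of the organocerium to the C9 carbonyl of the vinylogous ester and acid-induced allylic transposition with loss of methanol should give the 8-methoxy-Δ8-7-ketone, so that C9–C11 is made at a carbonyl carbon and no stereocentre has to be set here.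

Step 13
Reactants: 20 (5S,10S)-15-(tert-butyldiphenylsilyloxy)-8-methoxy-17-norlabda-8,13E-dien-7-one
Product: 22 (5S,7S,9R,10S)-15-(tert-butyldiphenylsilyloxy)-7-hydroxy-17-norlabd-13E-en-8-one, via allylic alcohol 21 (not isolated)
Conditions: NaBH4, CeCl3·7H2O, MeOH, −40 °C; then 0.5 M oxalic acid, THF/H2O, 0 °C → rt
Reagents that add atoms: water, O
Why: Luche 1,2-reduction by axial (α-face) hydride delivery should give the equatorial 7β-alcohol, and hydrolysis of the now unconjugated C8 enol ether should give the C8 ketone with protonation of C9 from the open α-face, the equatorial 9β side chain being also the thermodynamic epimer.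

Step 14
Reactants: 22 (5S,7S,9R,10S)-15-(tert-butyldiphenylsilyloxy)-7-hydroxy-17-norlabd-13E-en-8-one
Product: 23 (5S,7S,8R,9R,10S)-15-(tert-butyldiphenylsilyloxy)labd-13E-ene-7,8-diol
Conditions: MeMgBr (4 equiv), CeCl3, THF, −78 → 0 °C
Reagents that add atoms: methylmagnesium bromide, C[Mg]Br
Why: Grignard (organocerium) addition to the C8 ketone should follow the equatorial α-path, since the axial β-path is blocked by the 1,3-diaxial C10 methyl group, which gives the axial 8β-hydroxyl and the 8α-methyl group.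

Step 15
Reactants: 23 (5S,7S,8R,9R,10S)-15-(tert-butyldiphenylsilyloxy)labd-13E-ene-7,8-diol
Product: 24 (5S,7S,8R,9R,10S)-7-acetoxy-15-(tert-butyldiphenylsilyloxy)labd-13E-en-8-ol
Conditions: Ac2O, pyridine, DMAP (cat.), CH2Cl2, 0 °C → rt
Reagents that add atoms: acetic anhydride, CC(=O)OC(C)=O
Why: acylation should take place only at the secondary equatorial 7β-hydroxyl, because the 8β-hydroxyl is tertiary and axial and the primary hydroxyl is still silylated.

Step 16
Reactants: 24 (5S,7S,8R,9R,10S)-7-acetoxy-15-(tert-butyldiphenylsilyloxy)labd-13E-en-8-ol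
Product: 25 (5S,7S,8R,9R,10S)-7-acetoxylabd-13E-ene-8,15-diol
Conditions: HF·pyridine, THF/pyridine, 0 °C → rt
Reagents that add atoms: none
Why: fluoride cleavage of the primary silyl ether under buffered conditions should leave the acetate, the tertiary alcohol and the alkene untouched.

**Compound list**

1 | ethyl 2-methyl-3-oxobutanoate | CCOC(=O)C(C)C(C)=O | starting material
2 | ethyl 2-diazopropanoate | CCOC(=O)C(C)=[N+]=[N-] | intermediate
3 | 2,2-dimethylcyclopentan-1-one | CC1(C)CCCC1=O | starting material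
4 | ethyl (1S)-1,3,3-trimethyl-2-oxocyclohexane-1-carboxylate | CCOC(=O)[C@@]1(C)CCCC(C)(C)C1=O | intermediate
5 | 3-methoxyprop-1-yne | COCC#C | starting material
6 | lithium 3-methoxyprop-1-yn-1-ide (formed in the flask) | [Li]C#CCOC | intermediate
7 | ethyl (1S)-2-hydroxy-2-(3-methoxyprop-1-yn-1-yl)-1,3,3-trimethylcyclohexane-1-carboxylate (C2 epimers) | CCOC(=O)[C@@]1(C)CCCC(C)(C)C1(O)C#CCOC | intermediate
8 | ethyl (1S)-2-(3-methoxy-2-oxopropylidene)-1,3,3-trimethylcyclohexane-1-carboxylate (E/Z mixture; Z drawn) | CCOC(=O)[C@@]1(C)CCCC(C)(C)/C1=C/C(=O)COC | intermediate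
9 | (8aS)-3-hydroxy-2-methoxy-5,5,8a-trimethyl-6,7,8,8a-tetrahydronaphthalen-1(5H)-one | COC1=C(O)C=C2C(C)(C)CCC[C@]2(C)C1=O | intermediate
10 | (4aS,8aS)-3-hydroxy-2-methoxy-5,5,8a-trimethyl-4a,5,6,7,8,8a-hexahydronaphthalen-1(4H)-one | COC1=C(O)C[C@H]2C(C)(C)CCC[C@]2(C)C1=O | intermediate
11 | (4aS,8aS)-2,3-dimethoxy-5,5,8a-trimethyl-4a,5,6,7,8,8a-hexahydronaphthalen-1(4H)-one | COC1=C(OC)C[C@H]2C(C)(C)CCC[C@]2(C)C1=O | intermediate
12 | tert-butyl(but-3-yn-1-yloxy)dimethylsilane | C#CCCO[Si](C)(C)C(C)(C)C | starting material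
13 | (E)-[4-(tert-butyldimethylsilyloxy)-2-methylbut-1-en-1-yl]dimethylaluminium (formed in the flask) | C[Al](C)/C=C(\C)CCO[Si](C)(C)C(C)(C)C | intermediate
14 | (E)-5-(tert-butyldimethylsilyloxy)-3-methylpent-2-en-1-ol | OC/C=C(\C)CCO[Si](C)(C)C(C)(C)C | intermediate
15 | (E)-5-(tert-butyldimethylsilyloxy)-1-(tert-butyldiphenylsilyloxy)-3-methylpent-2-ene | CC(C)(C)[Si](C)(C)OCC/C(C)=C/CO[Si](c1ccccc1)(c1ccccc1)C(C)(C)C | intermediate
16 | (E)-5-(tert-butyldiphenylsilyloxy)-3-methylpent-3-en-1-ol | OCC/C(C)=C/CO[Si](c1ccccc1)(c1ccccc1)C(C)(C)C | intermediate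
17 | (E)-tert-butyl[(5-iodo-3-methylpent-2-en-1-yl)oxy]diphenylsilane | ICC/C(C)=C/CO[Si](c1ccccc1)(c1ccccc1)C(C)(C)C | intermediate
18 | (E)-[5-(tert-butyldiphenylsilyloxy)-3-methylpent-3-en-1-yl]lithium (formed in the flask) | [Li]CC/C(C)=C/CO[Si](c1ccccc1)(c1ccccc1)C(C)(C)C | intermediate
19 | (4aS,8aS)-1-[(E)-5-(tert-butyldiphenylsilyloxy)-3-methylpent-3-en-1-yl]-2,3-dimethoxy-5,5,8a-trimethyl-1,4,4a,5,6,7,8,8a-octahydronaphthalen-1-ol (C1 epimers; formed in the flask) | COC1=C(OC)C[C@H]2C(C)(C)CCC[C@]2(C)C1(O)CC/C(C)=C/CO[Si](c1ccccc1)(c1ccccc1)C(C)(C)C | intermediate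
20 | (5S,10S)-15-(tert-butyldiphenylsilyloxy)-8-methoxy-17-norlabda-8,13E-dien-7-one | COC1=C(CC/C(C)=C/CO[Si](c2ccccc2)(c2ccccc2)C(C)(C)C)[C@@]2(C)CCCC(C)(C)[C@@H]2CC1=O | intermediate
21 | (5S,7S,10S)-15-(tert-butyldiphenylsilyloxy)-8-methoxy-17-norlabda-8,13E-dien-7-ol (7β-OH; formed in the flask) | COC1=C(CC/C(C)=C/CO[Si](c2ccccc2)(c2ccccc2)C(C)(C)C)[C@@]2(C)CCCC(C)(C)[C@@H]2C[C@@H]1O | intermediate
22 | (5S,7S,9R,10S)-15-(tert-butyldiphenylsilyloxy)-7-hydroxy-17-norlabd-13E-en-8-one (7β-OH, 9β side chain) | O[C@H]1C[C@H]2C(C)(C)CCC[C@]2(C)[C@@H](CC/C(C)=C/CO[Si](c3ccccc3)(c3ccccc3)C(C)(C)C)C1=O | intermediate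
23 | (5S,7S,8R,9R,10S)-15-(tert-butyldiphenylsilyloxy)labd-13E-ene-7,8-diol (7β,8β-diol, 8α-CH3) | O[C@H]1C[C@H]2C(C)(C)CCC[C@]2(C)[C@@H](CC/C(C)=C/CO[Si](c3ccccc3)(c3ccccc3)C(C)(C)C)[C@@]1(C)O | intermediate
24 | (5S,7S,8R,9R,10S)-7-acetoxy-15-(tert-butyldiphenylsilyloxy)labd-13E-en-8-ol | CC(=O)O[C@H]1C[C@H]2C(C)(C)CCC[C@]2(C)[C@@H](CC/C(C)=C/CO[Si](c3ccccc3)(c3ccccc3)C(C)(C)C)[C@@]1(C)O | intermediate
25 | (5S,7S,8R,9R,10S)-7-acetoxylabd-13E-ene-8,15-diol (7β-OAc, 8β-OH, 8α-CH3, 9β side chain, 5α-H, 10β-CH3) | CC(=O)O[C@H]1C[C@H]2C(C)(C)CCC[C@]2(C)[C@@H](CC/C(C)=C/CO)[C@@]1(C)O | target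

**Step count and risks**

Total step count: 16. Longest linear sequence: 12 steps (steps 1–7 and 12–16, from 1); the side-chain branch is steps 8–11.

Steps most likely to fail:

1. Step 2 (proposed new method). The carbonyl of the α,α-disubstituted ketone may add the tertiary diazo carbon too slowly, so that the diazo ester decomposes or closes to an epoxide, or the catalyst may discriminate the faces poorly. Fallback: it sets out from 3. A BF3·OEt2-promoted homologation with ethyl diazoacetate (Tiffeneau–Demjanov-type, migration of the CH2 carbon) should give ethyl 3,3-dimethyl-2-oxocyclohexane-1-carboxylate F1. Enantioselective C-methylation of F1 (MeI, solid base, chiral quaternary ammonium phase-transfer catalyst, toluene) should then give 4, where the route is rejoined; ring enlargement and creation of the C10 stereocentre are thus separated.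

2. Step 3. The tertiary lithium or cerium alkoxide next to the ester may fragment by retro-aldol cleavage of the C5–C10 bond, or the nucleophile may be diverted to the ester. Fallback: it sets out from 4. A zinc-mediated Barbier allylation with 2-(bromomethyl)-3-methoxyprop-1-ene (Zn, THF/aq. NH4Cl), which passes through a non-basic zinc alkoxide, should give ethyl (1S)-2-hydroxy-2-[2-(methoxymethyl)prop-2-en-1-yl]-1,3,3-trimethylcyclohexane-1-carboxylate F2. Dehydration with the Burgess reagent should give the diene ethyl (1S)-2-[2-(methoxymethyl)prop-2-en-1-ylidene]-1,3,3-trimethylcyclohexane-1-carboxylate F3. Lemieux–Johnson cleavage (OsO4 cat., NaIO4) of its unhindered 1,1-disubstituted alkene should give 8, where the route is rejoined.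

3. Step 5. Interconversion of the (E)- and (Z)-enone may fail, or acylation by the neopentyl ester may be too slow, so that ring B does not close. Fallback: it sets out from 7 and closes the ring before the C5=C6 bond exists. Ru-catalysed trans-hydrosilylation ((EtO)3SiH, [Cp*Ru(MeCN)3]PF6, CH2Cl2) should give ethyl (1S)-2-hydroxy-2-[(Z)-3-methoxy-2-(triethoxysilyl)prop-1-en-1-yl]-1,3,3-trimethylcyclohexane-1-carboxylate F4. Tamao–Fleming oxidation (KF, KHCO3, H2O2) should give the β-hydroxy ketone ethyl (1S)-2-hydroxy-2-(3-methoxy-2-oxopropyl)-1,3,3-trimethylcyclohexane-1-carboxylate F5. Claisen closure of its dianion (LDA, 2.2 equiv, THF, −78 → 0 °C), which is protected against retro-aldol cleavage, should give (8aS)-3,4a-dihydroxy-2-methoxy-5,5,8a-trimethyl-4a,5,6,7,8,8a-hexahydronaphthalen-1(4H)-one F6. Acid dehydration (TsOH, benzene, reflux) should give 9, where the route is rejoined.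

Further compounds
F1 | step 2 | ethyl 3,3-dimethyl-2-oxocyclohexane-1-carboxylate | CCOC(=O)C1CCCC(C)(C)C1=O
F2 | step 3 | ethyl (1S)-2-hydroxy-2-[2-(methoxymethyl)prop-2-en-1-yl]-1,3,3-trimethylcyclohexane-1-carboxylate | CCOC(=O)[C@@]1(C)CCCC(C)(C)C1(O)CC(=C)COC
F3 | step 3 | ethyl (1S)-2-[2-(methoxymethyl)prop-2-en-1-ylidene]-1,3,3-trimethylcyclohexane-1-carboxylate | CCOC(=O)[C@@]1(C)CCCC(C)(C)C1=CC(=C)COC
F4 | step 5 | ethyl (1S)-2-hydroxy-2-[(Z)-3-methoxy-2-(triethoxysilyl)prop-1-en-1-yl]-1,3,3-trimethylcyclohexane-1-carboxylate | CCOC(=O)[C@@]1(C)CCCC(C)(C)C1(O)/C=C(/COC)[Si](OCC)(OCC)OCC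
F5 | step 5 | ethyl (1S)-2-hydroxy-2-(3-methoxy-2-oxopropyl)-1,3,3-trimethylcyclohexane-1-carboxylate | CCOC(=O)[C@@]1(C)CCCC(C)(C)C1(O)CC(=O)COC
F6 | step 5 | (8aS)-3,4a-dihydroxy-2-methoxy-5,5,8a-trimethyl-4a,5,6,7,8,8a-hexahydronaphthalen-1(4H)-one | COC1=C(O)CC2(O)C(C)(C)CCC[C@]2(C)C1=O
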